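The chair opened on an impossibility: ring formed by one constant and never drained cannot give the oak run, because its gain per minute, divided by the mean starting material, falls from 0.0321 min⁻¹ in the first stretch to 0.00582 min⁻¹ in the last.

| flask | starting material | temperature | remark | time |
|---|---|---|---|---|
| maple | 0.67 M | 65 °C | run made earlier |  |
| oak | 1.5 M | 80 °C | run made earlier |  |
| delta | 1.0 M | 70 °C |  | 80 min |
| gamma | 1.0 M | 90 °C |  | 80 min |

| run | time / min | ring / % | starting material / % |
|---|---|---|---|
| maple | 12.0 | 8.2 | 74.2 |
| maple | 25.0 | 13.6 | 56.2 |
| maple | 40.0 | 19.5 | 44.5 |
| maple | 50.0 | 21.0 | 39.4 |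
| maple | 60.0 | 22.5 | 35.5 |
| oak | 3.00 | 7.9 | 64.0 |
| oak | 6.00 | 13.9 | 47.7 |
| oak | 12.0 | 18.9 | 35.3 |
| oak | 20.0 | 22.1 | 30.6 |
| oak | 40.0 | 25.4 | 26.1 |

(readings scatter by 0.5 percentage points)



- the flask with the highest amount of ring, in percent of the starting material charged ("all alike" if they lie within 1.5 percentage points) (delta / gamma / all alike)
- final ring, as a percentage of the starting material charged, in delta
- final ring, as a percentage of the starting material charged, in gamma

The kineticist therefore proposed a pseudo-first-order balance: ring gain equals a making constant times starting material, less a drain constant times ring, the drain lumping the routes out of ring. She replaced each curve by its mean over two stretches, from charge to first reading and over the last 20.0 min, which gives two equations for two constants. The oak run read making 0.0337 min⁻¹ and drain 0.0333 min⁻¹, the maple run 0.00825 min⁻¹ and 0.00857 min⁻¹, all readings with their scatter. The analyst checked the error of the mean: for oak's first stretch, a logarithmic mean of starting material differs by 1.63%.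

The meeting carried forward the tracking ratio, making constant over drain constant, averaged over both runs: 0.988. The kineticist argued that gamma, at 90 °C against 80 °C in oak, should drain ring no slower than oak, since the drain read higher in oak than in maple, though those two runs differ in charge as well as in temperature. Taking oak's drain for gamma, the 80 min of gamma span 2.66 drain lives, so she expected ring in gamma to end near the ratio times the starting material then present. The readings do not give that amount, so the minutes record no figure.

The forecast, unlike these minutes, did give figures, 26% for delta and 26% for gamma, hence all alike: “They come out alike.”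

Delta ends with 26.0% ring and gamma with 10.5%, so delta holds more.

    2 starting material ⇌ open dimer (K = 3.00 M⁻¹, k = 0.0237 M⁻¹ min⁻¹, Ea = 78.0 kJ mol⁻¹, ΔH = −90.0 kJ mol⁻¹)
    starting material ⇌ ring (K = 2.60, k = 0.0141 min⁻¹, Ea = 100 kJ mol⁻¹, ΔH = −31.0 kJ mol⁻¹)
    ring → over-reaction product (k = 0.00540 min⁻¹, Ea = 112 kJ mol⁻¹)
    (constants at 70 °C)

In gamma, ring was made 1.12 times as fast as it was used up at 13.4 min, but 0.559 times as fast at 80.0 min, each step taken net, so ring was then falling. Beside that ring stand 10.1% starting material, for which the tracking ratio gives 10.0% against 10.5% found, and in the same gamma flask read at 2.5 h, 2.06% starting material gives 2.04% against 2.19% ring found.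

(The readings are simulated for an exercise; the scatter is artificial.)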